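The south-east flask was charged with 4.04 times the starting material of the north-east flask, yet after 60.0 min they hold 24% and 22% of their charges as intermediate, against a scatter of 1.5 percentage points on each reading.

| setting | south | north-east | south-east | beta | epsilon | delta | zeta |
|---|---|---|---|---|---|---|---|
| starting material | 0.094 M | 0.047 M | 0.19 M | 0.094 M (fed, over 2.40 h) | 0.094 M | 0.094 M | 0.094 M |
| coupling partner | 0.47 M | 0.47 M | 0.47 M | 0.470 M | 0.470 M | 0.470 M | 0.470 M |
| protic impurity | 9.4 mM | 9.4 mM | 9.4 mM | 9.40 mM | 9.40 mM | 9.40 mM | 9.40 mM |
| remark | run made earlier | run made earlier | run made earlier | all but starting material at the start; starting material goes in evenly over 2.40 h, the run ends at 3.0 h | a single well-mixed tank run continuously and read at steady state, 3.0 h in it on average | everything together in a closed stirred flask, run for 3.0 h | one stirred flow tank at steady state, fed with the mixture as stated, mean residence time 9.00 h |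
| time |  |  |  | 3.0 h |  | 3.0 h |  |

south run (percent of the starting material charged)

| time / h | intermediate / % | target / % |
|---|---|---|
| 0.200 | 12 | 1 |
| 0.667 | 23 | 12 |
| 1.00 | 20 | 20 |
| 1.50 | 21 | 28 |
| 2.50 | 13 | 38 |
| 3.00 | 9 | 41 |

north-east run (percent of the starting material charged)

| time / min | intermediate / % | target / % |
|---|---|---|
| 8.00 | 9 | 3 |
| 15.0 | 16 | 5 |
| 25.0 | 18 | 4 |
| 40.0 | 20 | 15 |
| 60.0 | 22 | 21 |
| 120 | 14 | 33 |

south-east run (percent of the starting material charged)

| time / min | intermediate / % | target / % |
|---|---|---|
| 8.00 | 10 | 0 |
| 15.0 | 17 | 3 |
| 25.0 | 20 | 4 |
| 40.0 | 23 | 12 |
| 60.0 | 24 | 22 |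
| 120 | 17 | 34 |

(scatter of a reading: 1.5 percentage points)

- the stated concentrations are those of everything mixed, before any reaction; amounts are the same in each set-up
- the numbers in the tables scatter by 1.5 percentage points (one standard deviation)
- the feed brings no volume worth counting
- the earlier runs were made in a closed, stirred flask

- the set-up with the highest amount of intermediate at the outlet or at the end, in percent of the starting material put in ("none" if the first two lie within 2 percentage points) (beta / epsilon / delta / zeta / none)
- amount of intermediate at the outlet or at the end, in percent of the starting material put in, beta
- amount of intermediate at the outlet or at the end, in percent of the starting material put in, epsilon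
- amount of intermediate at the outlet or at the end, in percent of the starting material put in, delta
- amount of intermediate at the outlet or at the end, in percent of the starting material put in, zeta

**What does that agreement allow?** Following one molecule. I take its fate in these runs as independent of the charge, which is pseudo-first-order behaviour, though at 120 min the south-east reading stands 3 points above the north-east one. So I read the south curve as the chance that a molecule of a given age is intermediate, and each vessel as a spread of ages.

**What do you carry?** The area under the south curve up to 3.0 h is 0.493 h. Call it the dwell, the average time one molecule spends as intermediate during that span.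

**Beta?** The feed runs evenly for 2.40 h and the run ends at 3.0 h, so ages spread evenly from 0.600 h upward. The part of the dwell from 0.667 h to 3.00 h is 0.399 h. Divided by that width, it gives 17.1%.

**But doesn't a fed flask run thin?** It may stand below the 0.047 M of the thinnest run. That lies outside the test, and I accept the risk.

**Zeta?** Its residence time of 9.00 h is far longer than the dwell, so the chance of catching a molecule as intermediate is dwell over residence time, 5.48%. The uncounted tail adds to this and early exits subtract from it.

**Delta and epsilon?** Delta is the south reading at its end, 9%. For epsilon I have no figure of my own.

The forecast names beta, with beta 18%, epsilon 12.5%, delta 9% and zeta 6%; for beta, “the batch curve averaged over ages 0.6–3 h gives about 18%”. My beta and zeta lie 0.90 points and 0.52 points below its values.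

The flasks give beta as best: beta 18.6%, epsilon 12.2%, delta 9.77%, zeta 5.97%.

    target ⇌ isomer of the product (K = 2.60, k = 0.00740 min⁻¹)
    coupling partner ⇌ dormant form (K = 4.60, k = 0.970 min⁻¹)
    intermediate → target (k = 0.0220 min⁻¹)
    starting material + coupling partner → intermediate + by-product (k = 0.150 L mol⁻¹ min⁻¹)
    starting material + protic impurity → quenched substrate (k = 13.0 L mol⁻¹ min⁻¹)

The half-life of intermediate on its way to target, 0.53 h, is shorter than the 3.0 h of the run. The delta flask, whose molecules reach that full age, ends at 9.77%, while the beta flask, with ages from 0.600 h upward, ends at 18.6%, against the 17.1% from its window of the dwell. In the zeta flask, the outlet share multiplied by the residence time makes 0.537 h, against a dwell of 0.493 h. Left until 30.0 h, the beta flask holds 0% as intermediate.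

The runs stem from a simulated flask with made-up constants.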